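## Retrosynthetic overview
1. 10 ⇒ 9: four benzyl ethers are removed last (the two outer phenols and the oxygen pair that must stay free).
2. 9 ⇒ 8 ⇒ 6: the key disconnection is the C(OH)–C(OH) bond of the catechol that will carry the benzoates. A carbene-catalysed ring-closing benzoin of an acyclic dienedial makes it: one CHO becomes an acyl anion, the other is attacked, and the adduct aromatises by tautomerisation.
3. 6 ⇒ 4 ⇒ 3: the aldehydes come from nitriles, and the enol oxygens are capped as benzyl ethers.
4. 3 ⇒ 2 × 1 + 2: a double Claisen condensation puts all six ring carbons and both aryl groups into one chain.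
5. Ring order: only the central ring is built (step 4). The two oxygen pairs differ by origin: oxalate O becomes free OH, aldehyde O becomes benzoate.

Assumption: the target has no stereocentre and no desymmetrised biaryl axis, so it is achiral. The only stereochemical issue is the alkene geometry of 3–6, which is erased on aromatisation.

## Route

Step 1
Reactants: 1 4-(benzyloxy)phenylacetonitrile (2 equiv); 2 diethyl oxalate
Product: 3 (2E,4E)-2,5-bis[4-(benzyloxy)phenyl]-3,4-dihydroxyhexa-2,4-dienedinitrile
Conditions: NaOEt (2.2 equiv), EtOH, reflux, 3 h; then 1 M HCl, 0 °C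
Reagents that add atoms: none
Why: Double crossed Claisen condensation, in which the benzylic nitrile anion acylates both ester groups of the non-enolisable oxalate and irreversible deprotonation of the strongly acidic bis(α-cyano enol) pulls the equilibrium to 3 (the classical ketipic dinitrile condensation of pulvinic acid chemistry), the labile enol geometry being drawn in its dipole-minimised E,E form.

Step 2
Reactants: 3 (2E,4E)-2,5-bis[4-(benzyloxy)phenyl]-3,4-dihydroxyhexa-2,4-dienedinitrile
Product: 4 (2E,4E)-3,4-bis(benzyloxy)-2,5-bis[4-(benzyloxy)phenyl]hexa-2,4-dienedinitrile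
Conditions: BnOH (2.4 equiv), PPh3 (2.4 equiv), DIAD (2.4 equiv), THF, 0 °C → rt
Reagents that add atoms: benzyl alcohol, OCc1ccccc1
Why: Mitsunobu O-alkylation, in which the acidic enol (pKa about 5) protonates the betaine and its metal-free W-shaped enolate attacks the benzyloxyphosphonium ion at oxygen because the carbon site is fully substituted, so each OBn ends anti to its nitrile (2E,4E) and each nitrile lies syn to the other half of the diene, as the later ring closure needs.

Step 3
Reactants: 4 (2E,4E)-3,4-bis(benzyloxy)-2,5-bis[4-(benzyloxy)phenyl]hexa-2,4-dienedinitrile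
Product: 6 (2E,4E)-3,4-bis(benzyloxy)-2,5-bis[4-(benzyloxy)phenyl]hexa-2,4-dienedial, via bis(aluminoaldimine) 5 (not isolated)
Conditions: i-Bu2AlH (2.5 equiv), CH2Cl2, −78 °C; then 1 M HCl, THF, 0 °C
Reagents that add atoms: water, O
Why: Nitrile-to-aldehyde reduction, in which i-Bu2AlH delivers one hydride to each N-complexed nitrile, the N-aluminated aldimine 5 resists further reduction at −78 °C, the benzyl and enol ethers are inert, and cold dilute acid hydrolyses the imine faster than the vinylogous ester with the E,E geometry retained.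

Step 4
Reactants: 6 (2E,4E)-3,4-bis(benzyloxy)-2,5-bis[4-(benzyloxy)phenyl]hexa-2,4-dienedial
Product: 9 4,5-bis(benzyloxy)-3,6-bis[4-(benzyloxy)phenyl]-1,2-phenylene dibenzoate, via hydroxydienone 7 (not isolated), via catechol 8 (not isolated)
Conditions: 2-(pentafluorophenyl)-6,7-dihydro-5H-pyrrolo[2,1-c][1,2,4]triazol-2-ium tetrafluoroborate (20 mol%), i-Pr2NEt (4 equiv), degassed THF (0.02 M), Ar, 45 °C; then BzCl (2.5 equiv), DMAP (10 mol%), 0 °C → rt
Reagents that add atoms: benzoyl chloride, O=C(Cl)c1ccccc1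
Why: Proposed new method: the carbene adds to one formyl group and proton transfer gives a Breslow intermediate whose formerly electrophilic carbon (acyl anion equivalent) attacks the second formyl carbon through a six-membered transition state (the homoenolate carbon is fully substituted and could only close a four-membered ring), loss of the carbene gives α-hydroxy dienone 7, which tautomerises irreversibly to catechol 8 so that retro-benzoin is shut off and any Z/E leakage of the push–pull enals (reversible 2H-pyran valence tautomerism) drains to product, and the air-sensitive catechol is trapped in the same flask by DMAP-catalysed benzoylation; the closest known reactions are the intramolecular benzoin condensation of biphenyl-2,2'-dicarbaldehyde to phenanthrene-9,10-diol and the acyl-anion (Stetter) chemistry of enals under the same electron-poor triazolium salts, which tolerates a full equivalent of catechol.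

Step 5
Reactants: 9 4,5-bis(benzyloxy)-3,6-bis[4-(benzyloxy)phenyl]-1,2-phenylene dibenzoate
Product: 10 4,5-dihydroxy-3,6-bis(4-hydroxyphenyl)-1,2-phenylene dibenzoate (target)
Conditions: H2 (1 atm), Pd/C (10 wt% Pd on carbon), EtOAc–THF, rt
Reagents that add atoms: none
Why: Catalytic hydrogenolysis cleaves all four benzylic C–O bonds under neutral conditions that leave aryl benzoates untouched, and acyl migration cannot occur because each benzoate is flanked by the other benzoate and an aryl-bearing carbon, not by a free hydroxyl.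

## Compound list
1 | 4-(benzyloxy)phenylacetonitrile | N#CCc1ccc(OCc2ccccc2)cc1 | starting material
2 | diethyl oxalate | CCOC(=O)C(=O)OCC | starting material
3 | (2E,4E)-2,5-bis[4-(benzyloxy)phenyl]-3,4-dihydroxyhexa-2,4-dienedinitrile (bis-enol of the 3,4-dioxoadiponitrile, geometry labile) | N#C/C(c1ccc(OCc2ccccc2)cc1)=C(O)\C(O)=C(c1ccc(OCc2ccccc2)cc1)/C#N | intermediate
4 | (2E,4E)-3,4-bis(benzyloxy)-2,5-bis[4-(benzyloxy)phenyl]hexa-2,4-dienedinitrile | N#C/C(c1ccc(OCc2ccccc2)cc1)=C(OCc1ccccc1)\C(OCc1ccccc1)=C(c1ccc(OCc2ccccc2)cc1)/C#N | intermediate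
5 | bis(N-diisobutylalumino)aldimine of 6 (not isolated, C=N geometry undefined) | CC(C)C[Al](CC(C)C)N=C/C(c1ccc(OCc2ccccc2)cc1)=C(OCc1ccccc1)\C(OCc1ccccc1)=C(c1ccc(OCc2ccccc2)cc1)/C=N[Al](CC(C)C)CC(C)C | intermediate
6 | (2E,4E)-3,4-bis(benzyloxy)-2,5-bis[4-(benzyloxy)phenyl]hexa-2,4-dienedial | O=C/C(c1ccc(OCc2ccccc2)cc1)=C(OCc1ccccc1)\C(OCc1ccccc1)=C(c1ccc(OCc2ccccc2)cc1)/C=O | intermediate
7 | 3,4-bis(benzyloxy)-2,5-bis[4-(benzyloxy)phenyl]-6-hydroxycyclohexa-2,4-dien-1-one (racemic, transient, not isolated) | O=C1C(O)C(c2ccc(OCc3ccccc3)cc2)=C(OCc2ccccc2)C(OCc2ccccc2)=C1c1ccc(OCc2ccccc2)cc1 | intermediate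
8 | 4,5-bis(benzyloxy)-3,6-bis[4-(benzyloxy)phenyl]benzene-1,2-diol (not isolated) | Oc1c(O)c(-c2ccc(OCc3ccccc3)cc2)c(OCc2ccccc2)c(OCc2ccccc2)c1-c1ccc(OCc2ccccc2)cc1 | intermediate
9 | 4,5-bis(benzyloxy)-3,6-bis[4-(benzyloxy)phenyl]-1,2-phenylene dibenzoate | O=C(Oc1c(OC(=O)c2ccccc2)c(-c2ccc(OCc3ccccc3)cc2)c(OCc2ccccc2)c(OCc2ccccc2)c1-c1ccc(OCc2ccccc2)cc1)c1ccccc1 | intermediate
10 | 4,5-dihydroxy-3,6-bis(4-hydroxyphenyl)-1,2-phenylene dibenzoate (achiral) | O=C(Oc1c(OC(=O)c2ccccc2)c(-c2ccc(O)cc2)c(O)c(O)c1-c1ccc(O)cc1)c1ccccc1 | target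

## Count and risks
Total step count: 5. Longest linear sequence: 5.

**Most likely to fail, first: step 4 (ring-closing benzoin).**
- The formyl groups are deactivated vinylogous esters.
- The carbene could add in a conjugate sense and expel benzyloxide.
- A carbene-mediated hydride shift could give a lactone.
- Oligomeric benzoins could compete with ring closure.

**Second: step 2 (O-benzylation).** C-benzylation or a poor E/Z ratio is possible. The fallback sets out from 3 and swaps enolate alkylation for nucleophilic vinylic substitution. POCl3 with i-Pr2NEt at 80 °C converts both enols into vinyl chlorides, giving (2E,4E)-2,5-bis[4-(benzyloxy)phenyl]-3,4-dichlorohexa-2,4-dienedinitrile F1. NaOBn in THF at 0 °C then replaces both chlorides by addition–elimination at the β-carbon of the acrylonitrile. Carbon alkylation is impossible in this step, and it returns to the route at 4.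

**Third: step 3 (nitrile reduction).** The aldimine nitrogen may cyclise onto the neighbouring enol-ether carbon, or the vinylogous ester may hydrolyse during work-up. The fallback sets out from 2 and avoids nitrogen altogether.
- Bought-in ethyl 4-(benzyloxy)phenylacetate F2 (2 equiv) is condensed with 2 (NaOEt, EtOH). This gives diethyl (2Z,4Z)-2,5-bis[4-(benzyloxy)phenyl]-3,4-dihydroxyhexa-2,4-dienedioate F3.
- Mitsunobu benzylation (BnOH, PPh3, DIAD) gives diethyl (2E,4E)-3,4-bis(benzyloxy)-2,5-bis[4-(benzyloxy)phenyl]hexa-2,4-dienedioate F4.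
- i-Bu2AlH (4.5 equiv, CH2Cl2, −78 → 0 °C) reduces it fully to (2E,4E)-3,4-bis(benzyloxy)-2,5-bis[4-(benzyloxy)phenyl]hexa-2,4-diene-1,6-diol F5.
- MnO2 in CH2Cl2 oxidises both allylic alcohols and returns to the route at 6.

## Further compounds
F1 | step 2 | (2E,4E)-2,5-bis[4-(benzyloxy)phenyl]-3,4-dichlorohexa-2,4-dienedinitrile | N#C/C(c1ccc(OCc2ccccc2)cc1)=C(Cl)\C(Cl)=C(c1ccc(OCc2ccccc2)cc1)/C#N
F2 | step 3 | ethyl 4-(benzyloxy)phenylacetate (bought in) | CCOC(=O)Cc1ccc(OCc2ccccc2)cc1
F3 | step 3 | diethyl (2Z,4Z)-2,5-bis[4-(benzyloxy)phenyl]-3,4-dihydroxyhexa-2,4-dienedioate (chelated bis-enol, geometry labile) | CCOC(=O)/C(c1ccc(OCc2ccccc2)cc1)=C(O)/C(O)=C(c1ccc(OCc2ccccc2)cc1)/C(=O)OCC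
F4 | step 3 | diethyl (2E,4E)-3,4-bis(benzyloxy)-2,5-bis[4-(benzyloxy)phenyl]hexa-2,4-dienedioate | CCOC(=O)/C(c1ccc(OCc2ccccc2)cc1)=C(OCc1ccccc1)\C(OCc1ccccc1)=C(c1ccc(OCc2ccccc2)cc1)/C(=O)OCC
F5 | step 3 | (2E,4E)-3,4-bis(benzyloxy)-2,5-bis[4-(benzyloxy)phenyl]hexa-2,4-diene-1,6-diol | OC/C(c1ccc(OCc2ccccc2)cc1)=C(OCc1ccccc1)\C(OCc1ccccc1)=C(c1ccc(OCc2ccccc2)cc1)/CO
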